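- Divide X by J in the south-east flask: the ratio reads 6.59 at 6.00 min and 7.22 at 25.0 min. You can carry this near-constant through the questions that keep the flask at 25 °C.

in all of them: J 1.5 M; E 280 mM
- south-east: temperature 25 °C; the very flask that is asked about, followed so far
- west: temperature 10 °C; run made earlier
- flask: temperature 25 °C; time 30 min

- south-east (time / min: X / %, J / %): 3.00: 74.6, 19.5; 6.00: 79.7, 12.1; 10.0: 78.3, 11.6; 15.0: 76.0, 10.7; 20.0: 74.6, 10.6; 25.0: 74.4, 10.3
- west (time / min: X / %, J / %): 6.00: 46.6, 52.4; 12.0: 69.0, 28.4; 20.0: 82.0, 14.7; 30.0: 87.5, 7.6; 40.0: 88.7, 5.3; 50.0: 88.3, 4.6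

(each reading ± 0.3 percentage points)

- what is taken out of X is counted as made
- what may be going on: J <-> X; D <-> Z; X + E <-> D + E; 2 E -> G
- additions bring no volume worth counting

- eta: at 30 min add E, 100 % of the amount charged, then wait 1.0 h
- beta: at 30 min take out 90 % of the X then present, then wait 1.0 h
- epsilon: at 30 min raise the temperature by 10 K, then wait 1.0 h
- delta: change nothing and wait 1.0 h more

- X, in percent of the J first charged, at 30 min
- the remedy with the largest gain of X, or "none" below 2 percentage points (eta / beta / epsilon / delta / none)
- X present, with what was taken out counted in, in percent of the J first charged, after eta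
- X present, with what was taken out counted in, in percent of the J first charged, after delta

- Here is the puzzle. J turns into X, yet between those two readings X falls from 79.7 % to 74.4 % while J falls too, from 12.1 % to 10.3 %.
- Add the two to clear it up. Their sum, the pool, sinks from 91.8 % to 84.7 % of the charge.
- The pool share, X over X plus J, reads 86.8 % at first and 87.8 % at the last reading, so it barely moves.
- Picture two tanks joined by a wide pipe, with a slow leak from the pair. Both levels sink and keep their ratio. Chemists call this a quasi-equilibrium.
- So freeze the share and follow the pool. My reckoning repeats the last drop in the pool, which gives 84.2 % at 30 min, and X is then 74.0 %.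
- Beta removes 66.6 %. That leaves a pool of 17.6 %, which refills X to 15.5 %. The total is 82.1 % before further leakage, a gain of 8.1 percentage points, above the mark of 2 points. I pick beta.
- The west run at 10 °C reads a share of 95.0 %, higher than at 25 °C, so I expect epsilon to lower the share.
- The forecast gives 74 %, picks beta, with 71 % after eta and 72.8 % after delta, and says “Taking out X pulls J across”.
- The flask gives 73.2 % at 30 min. The best remedy is beta, gaining 7.7 points. Eta ends at 57.6 % and delta at 68.8 %.

    J ⇌ X (K = 7.00, k = 0.0116 /s, Ea = 86.0 kJ/mol, ΔH = −48.0 kJ/mol)
    D ⇌ Z (K = 1.10, k = 0.00727 /s, Ea = 76.0 kJ/mol, ΔH = −70.0 kJ/mol)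
    X + E ⇌ D + E, rate k3*[E]*[X] forward; the back reaction follows from the equilibrium constant (K = 1.10, k = 0.00686 /M/s, Ea = 71.0 kJ/mol, ΔH = −13.0 kJ/mol)
    2 E → G (k = 0.0466 /M/s, Ea = 41.0 kJ/mol)
    (constants at 25 °C)

At 30.0 min this flask holds E at 2.08 % of its charge and G at 97.9 %, and eta, which adds E, loses 16 points. D and Z then stand at 7.90 % and 8.47 %, which leaves a pool of 83.6 %. Times the share, that gives 73.4 % of X, and the flask held 73.2 %. The same flask read at 8.00 min has D at 5.16 % and Z at 4.68 %, so its pool is 90.2 %. The share turns that into 79.2 %, and that flask held 78.6 %.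

The numbers in the tables were generated by integration with constants of no real substance; the scatter is artificial.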